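**Retrosynthetic overview**
- The epoxide comes last from hydroxyl-directed epoxidation of the Z-cyclononene tertiary allylic alcohol. The butenolide comes just before it, by acetonide release and lactonization of a Z-γ-alkoxy enoate.
- The nine-membered ring (the only carbocycle) is closed at C9–C10 by a visible-light palladium radical Heck reaction between a halomethyl ketone and the linalool vinyl group.
- The C4a–C11a bond and both ring CH stereocentres come from an Ireland–Claisen rearrangement that relays the C12 carbinol configuration.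
- The C4–C12 bond comes from vinylalumination of a linalool-derived ynoate onto an aldehyde made from D-erythronolactone acetonide (Felkin control).
- Ring order: dioxolane (bought) → nine-membered carbocycle → butenolide → epoxide.

Labels (xenicane numbering): C1 = CH2OH carbon; C3 = lactone C=O; C4 = butenolide α-carbon; C4a, C11a = ring CH carbons bearing the butenolide and C1; C5, C6 = ring CH2; C7 = C(OH)CH3; C8, C9 = epoxide CH; C10 = ring CH2; C11 = C(=C19H2); C12 = butenolide β-CH; C13 = lactone O–CH; C14 = CH(OH); C15 = C(OH)(CH3)2.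

Assumption: (S)-(+)-linalool of high enantiomeric purity, 2,3-O-isopropylidene-D-erythronolactone and 3-(tert-butyldiphenylsilyloxy)propanoic acid are taken as purchasable.

**Step 1**
Reactants: 1 (S)-(+)-linalool
Product: 3 (5S)-5-ethenyl-5-methyloxolan-2-ol (lactol form of (4S)-4-hydroxy-4-methylhex-5-enal), via ozonide 2 (not isolated)
Conditions: O3, CH2Cl2, −78 °C (stopped when 1 is consumed); Me2S, −78 → 25 °C
Reagents that add atoms: ozone, [O-][O+]=O
Why: Ozonolysis; the electron-rich trisubstituted alkene reacts far faster than the vinyl group deactivated by the allylic hydroxyl, and the purchased C7 stereocentre is untouched.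

**Step 2**
Reactants: 3 (5S)-5-ethenyl-5-methyloxolan-2-ol
Product: 4 (3S)-3-methylhept-1-en-6-yn-3-ol
Conditions: dimethyl (1-diazo-2-oxopropyl)phosphonate, K2CO3, MeOH, 0 → 25 °C
Reagents that add atoms: Ohira–Bestmann reagent, CC(=O)C(=[N+]=[N-])P(=O)(OC)OC
Why: Seyferth–Gilbert homologation (Ohira–Bestmann variant); the lactol reacts through its open aldehyde form under conditions that leave the tertiary allylic alcohol alone.

**Step 3**
Reactants: 4 (3S)-3-methylhept-1-en-6-yn-3-ol
Product: 6 methyl (6S)-6-hydroxy-6-methyloct-7-en-2-ynoate, via dilithio dianion 5 (not isolated)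
Conditions: n-BuLi (2.1 equiv), THF, −78 °C; ClCO2Me (1.0 equiv), −78 °C; aq. NH4Cl
Reagents that add atoms: methyl chloroformate, COC(=O)Cl
Why: Acetylide acylation; in the dianion the carbon nucleophile reacts much faster than the hindered tertiary alkoxide, so one equivalent of chloroformate gives the ynoate.

**Step 4**
Reactants: 7 2,3-O-isopropylidene-D-erythronolactone
Product: 8 2-[(4R,5R)-5-(hydroxymethyl)-2,2-dimethyl-1,3-dioxolan-4-yl]propan-2-ol
Conditions: MeMgBr (3.5 equiv), THF, 0 → 25 °C
Reagents that add atoms: methylmagnesium bromide, C[Mg]Br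
Why: Double Grignard addition opens the lactone to the dimethyl carbinol; both stereocentres (future C13 and C14) come unchanged from the chiral pool.

**Step 5**
Reactants: 8 2-[(4R,5R)-5-(hydroxymethyl)-2,2-dimethyl-1,3-dioxolan-4-yl]propan-2-ol
Product: 9 bis(triethylsilyl) ether of 8
Conditions: Et3SiOTf (2.3 equiv), 2,6-lutidine, CH2Cl2, −78 → 0 °C
Reagents that add atoms: triethylsilyl triflate, CC[Si](CC)(CC)OS(=O)(=O)C(F)(F)F
Why: Exhaustive silylation with the reactive triflate protects the tertiary alcohol and prepares the primary silyl ether for direct oxidation.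

**Step 6**
Reactants: 9 bis(triethylsilyl) ether of 8
Product: 10 (4S,5R)-2,2-dimethyl-5-[2-(triethylsilyloxy)propan-2-yl]-1,3-dioxolane-4-carbaldehyde
Conditions: (COCl)2, DMSO, CH2Cl2, −78 °C; Et3N, −78 → −30 °C
Reagents that add atoms: none
Why: Swern oxidation applied directly to the silyl ether; the chlorosulfonium salt cleaves only the unhindered primary Si–O bond and oxidizes it, and the low temperature keeps the cis-dioxolane aldehyde from epimerizing.

**Step 7**
Reactants: 6 methyl (6S)-6-hydroxy-6-methyloct-7-en-2-ynoate; 10 (4S,5R)-2,2-dimethyl-5-[2-(triethylsilyloxy)propan-2-yl]-1,3-dioxolane-4-carbaldehyde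
Product: 12 methyl (2Z,6S)-6-hydroxy-2-[(R)-hydroxy{(4R,5R)-2,2-dimethyl-5-[2-(triethylsilyloxy)propan-2-yl]-1,3-dioxolan-4-yl}methyl]-6-methylocta-2,7-dienoate, via vinylalane 11 (not isolated)
Conditions: i-Bu2AlH (2.2 equiv), NMO (2.4 equiv), THF, 0 °C, then 6; then 10, 0 → 25 °C; aq. KNaC4H4O6
Reagents that add atoms: none
Why: Vinylalumination (reductive Morita–Baylis–Hillman-type aldol); cis H–Al addition across the ynoate fixes the Z geometry (C5 cis to the ester), and Felkin–Anh attack on the chiral-pool aldehyde, anti to the C13–O bond, sets C12 as R.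

**Step 8**
Reactants: 12 (the C12 allylic alcohol); 13 3-(tert-butyldiphenylsilyloxy)propanoic acid
Product: 14 C12 (R) 3-(tert-butyldiphenylsilyloxy)propanoate of 12
Conditions: DCC, DMAP (cat.), CH2Cl2, 0 → 25 °C
Reagents that add atoms: none
Why: Steglich esterification acylates the secondary allylic alcohol with retention at C12, while the tertiary C7 hydroxyl is too hindered to react.

**Step 9**
Reactants: 14 C12 (R) ester
Product: 17 C11 carboxylic acid (C11a S bearing C1H2OSi(t-Bu)Ph2; C4a S; C4=C12 Z with C13 cis to the methyl ester), via silyl ketene acetal 15 (not isolated), via trimethylsilyl ester 16 (not isolated)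
Conditions: LiN(i-Pr)2 (2.3 equiv), Me3SiCl (4 equiv), THF, −78 → 45 °C; then H2O, citric acid (pH 4)
Reagents that add atoms: none
Why: Ireland–Claisen rearrangement; kinetic enolization gives the E(O) enolate, and a chair transition state with the dioxolanyl group pseudo-equatorial transfers the C12 configuration to C4a (S), sets C11a anti to it, and places C13 cis to the ester on the new C4=C12 bond.

**Step 10**
Reactants: 17 C11 carboxylic acid
Product: 18 C11 N-methoxy-N-methylamide
Conditions: MeNHOMe·HCl, EDC·HCl, HOBt, i-Pr2NEt, CH2Cl2, 0 → 25 °C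
Reagents that add atoms: N,O-dimethylhydroxylamine hydrochloride, CNOC.Cl
Why: Carbodiimide amide coupling under near-neutral conditions, so the α stereocentre C11a and the β-silyloxy group are not disturbed.

**Step 11**
Reactants: 18 C11 N-methoxy-N-methylamide
Product: 19 C11 chloromethyl ketone (C10 = CH2Cl)
Conditions: ICH2Cl (3 equiv), MeLi·LiBr (3 equiv), THF, −78 °C; aq. NH4Cl
Reagents that add atoms: chloroiodomethane, ClCI
Why: Carbenoid homologation; LiCH2Cl made in the flask adds once to the Weinreb amide through a stable chelated tetrahedral intermediate, and at −78 °C the hindered conjugated methyl ester is not attacked.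

**Step 12**
Reactants: 19 C11 chloromethyl ketone
Product: 21 (3Z,5S,8S,9S)-cyclonon-3-en-1-one (ring C11–C10–C9=C8–C7–C6–C5–C4a–C11a; side chains unchanged), via iodomethyl ketone 20 (not isolated)
Conditions: NaI (1.5 equiv), Pd(OAc)2 (10 mol %), Xantphos (20 mol %), K2CO3 (2 equiv), PhH–MeCN (9:1), 0.002 M, blue LEDs (450 nm), 25 °C
Reagents that add atoms: none
Why: Proposed new method: a visible-light palladium radical Heck ring closure in the 9-endo mode. The photoexcited zerovalent palladium–Xantphos complex reduces iodide 20 to an electrophilic α-keto radical paired with monovalent palladium. This radical adds to the terminal carbon (C9) of the electron-rich vinyl carbinol, a polarity-matched partner, whereas the C4=C12 enoate is electron-poor and hindered. The C8 radical recombines with palladium, and β-hydride elimination can only use a C9 hydrogen because C7 is quaternary, so the C8=C9 alkene results and the ring is expected to hold it Z. No stereocentre is touched. The closest known chemistry is the visible-light palladium alkyl Heck reaction of alkyl halides, including endo-selective cyclizations, and 8-endo cyclizations of α-carbonyl radicals.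

**Step 13**
Reactants: 21 cyclononenone
Product: 22 C11 methylidene compound (C11=C19H2; C11a now R by priority change)
Conditions: Zn, CH2Br2, TiCl4, THF–CH2Cl2, 0 → 25 °C
Reagents that add atoms: dibromomethane, BrCBr
Why: Takai–Lombardo methylenation; the non-basic zinc–titanium methylene reagent converts the β,γ-unsaturated ketone without enolization, so C11a is not epimerized, C8=C9 is not conjugated, the C1 silyl ether is not eliminated, and the ester is left alone.

**Step 14**
Reactants: 22 C11 methylidene compound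
Product: 23 butenolide triol with C1–OSi(t-Bu)Ph2
Conditions: AcOH–H2O–THF (3:1:1), 45 °C
Reagents that add atoms: none
Why: Acid hydrolysis removes the acetonide and the tertiary triethylsilyl ether, and the freed C13 hydroxyl, cis to the methyl ester, lactonizes (5-exo) to the butenolide; the tert-butyldiphenylsilyl ether survives.

**Step 15**
Reactants: 23 butenolide triol with C1–OSi(t-Bu)Ph2
Product: 24 C8–C9 epoxide (1R,2S,5S,6R,9R in the 10-oxabicyclo[7.1.0]decane numbering of 25)
Conditions: VO(acac)2 (5 mol %), t-BuOOH (1.2 equiv), CH2Cl2, 0 °C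
Reagents that add atoms: tert-butyl hydroperoxide, CC(C)(C)OO
Why: Hydroxyl-directed (Sharpless–Michaelson) epoxidation; the vanadium alkoxide of the C7 alcohol delivers oxygen to the adjacent Z alkene on the face syn to the hydroxyl, as established for medium-ring Z-allylic alcohols, which sets C8 and C9; the exocyclic methylene has no free hydroxyl in reach and the butenolide is electron-poor.

**Step 16**
Reactants: 24 C8–C9 epoxide
Product: 25 (5R)-5-[(1R)-1,2-dihydroxy-2-methylpropyl]-3-[(1R,2S,5S,6R,9R)-2-hydroxy-6-(hydroxymethyl)-2-methyl-7-methylidene-10-oxabicyclo[7.1.0]decan-5-yl]furan-2(5H)-one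
Conditions: Bu4NF, AcOH (1:1), THF, 0 → 25 °C
Reagents that add atoms: none
Why: Buffered fluoride desilylation frees the C1 alcohol without opening the epoxide or epimerizing the base-sensitive butenolide γ-centre.

**Compound list**
1 | (S)-(+)-linalool, (3S)-3,7-dimethylocta-1,6-dien-3-ol | C=C[C@@](C)(O)CCC=C(C)C | starting material
2 | 6,7-ozonide (1,2,4-trioxolane) of 1 | C=C[C@@](C)(O)CCC1OOC(C)(C)O1 | intermediate
3 | (5S)-5-ethenyl-5-methyloxolan-2-ol (anomer mixture) | C=C[C@]1(C)CCC(O)O1 | intermediate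
4 | (3S)-3-methylhept-1-en-6-yn-3-ol | C=C[C@@](C)(O)CCC#C | intermediate
5 | dilithio dianion of 4 (lithium alkoxide, lithium acetylide) | C=C[C@@](C)(O[Li])CCC#C[Li] | intermediate
6 | methyl (6S)-6-hydroxy-6-methyloct-7-en-2-ynoate | C=C[C@@](C)(O)CCC#CC(=O)OC | intermediate
7 | 2,3-O-isopropylidene-D-erythronolactone, (3aR,6aR)-2,2-dimethyldihydrofuro[3,4-d][1,3]dioxol-4(3aH)-one | CC1(C)O[C@@H]2COC(=O)[C@@H]2O1 | starting material
8 | 2-[(4R,5R)-5-(hydroxymethyl)-2,2-dimethyl-1,3-dioxolan-4-yl]propan-2-ol | CC1(C)O[C@H](CO)[C@@H](O1)C(C)(C)O | intermediate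
9 | bis(triethylsilyl) ether of 8 (4R,5R) | CC1(C)O[C@H](CO[Si](CC)(CC)CC)[C@@H](O1)C(C)(C)O[Si](CC)(CC)CC | intermediate
10 | (4S,5R)-2,2-dimethyl-5-[2-(triethylsilyloxy)propan-2-yl]-1,3-dioxolane-4-carbaldehyde | CC1(C)O[C@H](C=O)[C@@H](O1)C(C)(C)O[Si](CC)(CC)CC | intermediate
11 | vinylalane: methyl (6S)-2-(diisobutylalumanyl)-6-[(diisobutylalumanyl)oxy]-6-methylocta-2,7-dienoate, H and Al cis | C=C[C@@](C)(O[Al](CC(C)C)CC(C)C)CC/C=C(\C(=O)OC)[Al](CC(C)C)CC(C)C | intermediate
12 | methyl (2Z,6S)-6-hydroxy-2-[(R)-hydroxy{(4R,5R)-2,2-dimethyl-5-[2-(triethylsilyloxy)propan-2-yl]-1,3-dioxolan-4-yl}methyl]-6-methylocta-2,7-dienoate | C=C[C@@](C)(O)CC/C=C(\C(=O)OC)[C@@H](O)[C@H]1OC(C)(C)O[C@H]1C(C)(C)O[Si](CC)(CC)CC | intermediate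
13 | 3-(tert-butyldiphenylsilyloxy)propanoic acid | OC(=O)CCO[Si](c1ccccc1)(c1ccccc1)C(C)(C)C | starting material
14 | C12 (R) 3-(tert-butyldiphenylsilyloxy)propanoate of 12 (2Z, 6S, dioxolane 4R,5R) | C=C[C@@](C)(O)CC/C=C(\C(=O)OC)[C@@H](OC(=O)CCO[Si](c1ccccc1)(c1ccccc1)C(C)(C)C)[C@H]2OC(C)(C)O[C@H]2C(C)(C)O[Si](CC)(CC)CC | intermediate
15 | (E)-O-trimethylsilyl ketene acetal of 14 (CH2OSi cis to the allylic oxygen; C7–OSiMe3) | C=C[C@@](C)(O[Si](C)(C)C)CC/C=C(\C(=O)OC)[C@@H](O/C(O[Si](C)(C)C)=C\CO[Si](c1ccccc1)(c1ccccc1)C(C)(C)C)[C@H]2OC(C)(C)O[C@H]2C(C)(C)O[Si](CC)(CC)CC | intermediate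
16 | trimethylsilyl ester of 17 with C7–OSiMe3 | C=C[C@@](C)(O[Si](C)(C)C)CC[C@@H]([C@@H](CO[Si](c1ccccc1)(c1ccccc1)C(C)(C)C)C(=O)O[Si](C)(C)C)/C(C(=O)OC)=C/[C@H]2OC(C)(C)O[C@H]2C(C)(C)O[Si](CC)(CC)CC | intermediate
17 | C11 carboxylic acid (C11a S, C4a S, C7 S, C4=C12 Z, dioxolane 4R,5R) | C=C[C@@](C)(O)CC[C@@H]([C@@H](CO[Si](c1ccccc1)(c1ccccc1)C(C)(C)C)C(=O)O)/C(C(=O)OC)=C/[C@H]2OC(C)(C)O[C@H]2C(C)(C)O[Si](CC)(CC)CC | intermediate
18 | C11 N-methoxy-N-methylamide of 17 | C=C[C@@](C)(O)CC[C@@H]([C@@H](CO[Si](c1ccccc1)(c1ccccc1)C(C)(C)C)C(=O)N(C)OC)/C(C(=O)OC)=C/[C@H]2OC(C)(C)O[C@H]2C(C)(C)O[Si](CC)(CC)CC | intermediate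
19 | C11 chloromethyl ketone | C=C[C@@](C)(O)CC[C@@H]([C@@H](CO[Si](c1ccccc1)(c1ccccc1)C(C)(C)C)C(=O)CCl)/C(C(=O)OC)=C/[C@H]2OC(C)(C)O[C@H]2C(C)(C)O[Si](CC)(CC)CC | intermediate
20 | C11 iodomethyl ketone | C=C[C@@](C)(O)CC[C@@H]([C@@H](CO[Si](c1ccccc1)(c1ccccc1)C(C)(C)C)C(=O)CI)/C(C(=O)OC)=C/[C@H]2OC(C)(C)O[C@H]2C(C)(C)O[Si](CC)(CC)CC | intermediate
21 | (3Z,5S,8S,9S)-9-[(tert-butyldiphenylsilyloxy)methyl]-5-hydroxy-5-methyl-8-[(Z)-enoate–dioxolane side chain]cyclonon-3-en-1-one | O=C1C/C=C\[C@@](C)(O)CC[C@H](/C(C(=O)OC)=C/[C@H]2OC(C)(C)O[C@H]2C(C)(C)O[Si](CC)(CC)CC)[C@H]1CO[Si](c3ccccc3)(c4ccccc4)C(C)(C)C | intermediate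
22 | C11 methylidene analogue of 21 (C11a R, C4a S, C7 S, C8=C9 Z) | C=C1C/C=C\[C@@](C)(O)CC[C@H](/C(C(=O)OC)=C/[C@H]2OC(C)(C)O[C@H]2C(C)(C)O[Si](CC)(CC)CC)[C@H]1CO[Si](c3ccccc3)(c4ccccc4)C(C)(C)C | intermediate
23 | butenolide triol, C1 tert-butyldiphenylsilyl ether (C13 R, C14 R) | C=C1C/C=C\[C@@](C)(O)CC[C@H](C2=C[C@H]([C@@H](O)C(C)(C)O)OC2=O)[C@H]1CO[Si](c3ccccc3)(c4ccccc4)C(C)(C)C | intermediate
24 | C8–C9 cis-epoxide of 23, oxygen syn to the C7 hydroxyl | C=C1C[C@H]2O[C@H]2[C@@](C)(O)CC[C@H](C3=C[C@H]([C@@H](O)C(C)(C)O)OC3=O)[C@H]1CO[Si](c4ccccc4)(c5ccccc5)C(C)(C)C | intermediate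
25 | (5R)-5-[(1R)-1,2-dihydroxy-2-methylpropyl]-3-[(1R,2S,5S,6R,9R)-2-hydroxy-6-(hydroxymethyl)-2-methyl-7-methylidene-10-oxabicyclo[7.1.0]decan-5-yl]furan-2(5H)-one | C=C1C[C@H]2O[C@H]2[C@@](C)(O)CC[C@H](C2=C[C@H]([C@@H](O)C(C)(C)O)OC2=O)[C@H]1CO | target

**Step count and risks**
Total step count: 16. Longest linear sequence: 13 (steps 1–3 and 7–16 from 1; the branch from 7 is equally long through steps 4–6 and 7–16).

The three steps most likely to fail:

Step 12 (the proposed photochemical ring closure). The 9-endo addition is slow and competes with 6-endo attack of the α-keto radical on the C4=C12 enoate, with simple reduction of the carbon–halogen bond, and with E/Z or conjugative isomerization of the new alkene. The fallback uses known chemistry and sets out from Weinreb amide 18. CH2=CHCH2MgBr (THF, −78 °C) gives the allyl ketone F1. Ring-closing metathesis of its two terminal alkenes with the second-generation Hoveyda–Grubbs catalyst (10 mol %, 1,4-benzoquinone, toluene, 0.001 M, 80 °C) closes the Z-cyclononene and comes back to the route at 21.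

Step 9 (Ireland–Claisen rearrangement). The amide base can also deprotonate the enoate at C5 or add to it, the β-silyloxy enolate can eliminate, and the chair preference may be eroded by strain between the C4 ester and the dioxolanyl group. The fallback sets out from alcohol 12 and uses a base-free amide-acetal (Eschenmoser–Claisen) rearrangement. Heating 12 with the morpholine amide acetal F2 (xylene, 140 °C) gives, through the same chair arrangement, the morpholine amide F3. Addition of LiCH2Cl (ICH2Cl, MeLi·LiBr, THF, −78 °C) to this amide comes back to the route at 19.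

Step 7 (vinylalumination). The aldol step may give poor Felkin selectivity or erode the Z geometry through the aluminium allenoate. The fallback sets out from ynoate 6. The same hydroalumination is quenched with I2 to give the α-iodo enoate F4. A Nozaki–Hiyama–Kishi coupling of F4 with aldehyde 10 (CrCl2, NiCl2 cat., DMF–THF, 25 °C), which retains alkene geometry and also follows Felkin control, comes back to the route at 12.

**Further compounds**
F1 | step 12 | C11 allyl ketone (C11(=O)–CH2–CH=CH2; otherwise as 18) | C=C[C@@](C)(O)CC[C@@H]([C@@H](CO[Si](c1ccccc1)(c1ccccc1)C(C)(C)C)C(=O)CC=C)/C(C(=O)OC)=C/[C@H]2OC(C)(C)O[C@H]2C(C)(C)O[Si](CC)(CC)CC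
F2 | step 9 | 4-[3-(tert-butyldiphenylsilyloxy)-1,1-dimethoxypropyl]morpholine | COC(OC)(CCO[Si](c1ccccc1)(c1ccccc1)C(C)(C)C)N1CCOCC1
F3 | step 9 | C11 morpholine amide (stereochemistry as 17) | C=C[C@@](C)(O)CC[C@@H]([C@@H](CO[Si](c1ccccc1)(c1ccccc1)C(C)(C)C)C(=O)N1CCOCC1)/C(C(=O)OC)=C/[C@H]2OC(C)(C)O[C@H]2C(C)(C)O[Si](CC)(CC)CC
F4 | step 7 | methyl (2E,6S)-6-hydroxy-2-iodo-6-methylocta-2,7-dienoate (C5 cis to the ester) | C=C[C@@](C)(O)CC/C=C(\C(=O)OC)I
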